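## Retrosynthetic overview

1. The target is (13R)-ent-labd-8-en-15-oic acid (5R,10R) bound to one primary oxygen of a 1-acetylglycerol (glycerol C2 = R). The last disconnection is acid plus (S)-glycidyl acetate by epoxide opening.
2. Enabling feature: ring A (C1–C5, C10) is bare between C1 and C4. An unfunctionalised C2–C3 ethano bridge is held between the gem-dimethyl carbon C4 (a tertiary-radical site, retron isopropenyl) and C1, a CH2 on quaternary C10 (retron non-enolisable aldehyde). Both anchors sit trans on the adjacent ring-B atoms C5 and C10.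
3. Key disconnection: ring A is cut at C1–C2 and C3–C4. C2–C3 comes from vinyltriphenylphosphonium bromide in an iron-hydride-initiated radical addition, ylide formation and intramolecular Wittig annulation. Phosphorus leaves as Ph3P=O, and the C1=C2 alkene is then hydrogenated.
4. Ring B is bought as (S)-carvone, which supplies C5 and the para C8-methyl/C5-isopropenyl pattern. C10 is relayed from C5 by two α′-alkylations (methyl first, then C1 as an acetal). The C8=C9 alkene and the C9–C11 bond come from reductive enol triflation and Negishi coupling with a zinc reagent made from methyl (R)-3-methylglutarate (C13).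
5. Ring order: B (chiral pool), then A (key step). The glyceride is attached last.

Key step: step 8

Remark: labdane numbering is used for positions (ring A C1–C5/C10, ring B C5–C10, side chain C11–C16). (S)-Carvone, methyl (R)-3-methylglutarate, vinyltriphenylphosphonium bromide, isopropoxy(phenyl)silane and (R)-glycidol are taken as commercial.

## Route

Step 1
Reactants: 1 (S)-(+)-carvone
Product: 3 (5S,6RS)-2,6-dimethyl-5-(prop-1-en-2-yl)cyclohex-2-en-1-one (6-methylcarvone; C6 epimer mixture), via carvone lithium dienolate 2 (not isolated)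
Conditions: LDA (1.05 equiv), THF, −78 °C; MeI, −78 → 0 °C
Reagents that add atoms: iodomethane, CI
Why: Kinetic α′-deprotonation of the cross-conjugated enone followed by SN2 enolate methylation is standard for carvone; the new centre (later C10) forms as an epimer mixture that is planarised again in step 2, and C5 is bought with 1.

Step 2
Reactants: 3 6-methylcarvone
Product: 6 (5R,6S)-6-(dimethoxymethyl)-2,6-dimethyl-5-(prop-1-en-2-yl)cyclohex-2-en-1-one, via methylcarvone lithium dienolate 4 (not isolated), via silyl dienol ether 5 (not isolated)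
Conditions: LDA, THF, −78 °C; TMSCl, −78 → 0 °C; pentane filtration, solvent switch to CH2Cl2; HC(OMe)3 (2 equiv), TMSOTf (10 mol %), −78 °C
Reagents that add atoms: trimethyl orthoformate, COC(OC)OC
Why: This is a Mukaiyama-type alkylation of a silyl enol ether by the orthoformate-derived dimethoxycarbenium ion, and in cyclohexadiene 5 allylic strain with the C10 methyl group holds the C5 isopropenyl group pseudoaxial, so the electrophile bonds to C10 on the opposite face and C1 ends trans to isopropenyl with methyl cis to it (the trans-decalin relationship), which is why methyl is introduced first and C1 second.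

Step 3
Reactants: 6 keto acetal
Product: 8 (5R,6R)-6-(dimethoxymethyl)-2,6-dimethyl-5-(prop-1-en-2-yl)cyclohex-1-en-1-yl trifluoromethanesulfonate, via lithium enolate 7 (not isolated)
Conditions: L-Selectride (1.05 equiv), THF, −78 °C; Comins' reagent (1.2 equiv), −78 → 0 °C
Reagents that add atoms: Comins' reagent, N-(5-chloropyridin-2-yl)bis(trifluoromethanesulfonimide), Clc1ccc(nc1)N(S(=O)(=O)C(F)(F)F)S(=O)(=O)C(F)(F)F
Why: Conjugate hydride delivery by the bulky borohydride to an enone whose carbonyl group is shielded by the quaternary neighbour gives the C8=C9 enolate regiospecifically, and O-sulfonylation fixes it as the enol triflate (reductive enol triflation) without touching a stereocentre.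

Step 4
Reactants: 9 methyl (R)-3-methylglutarate [(3R)-5-methoxy-3-methyl-5-oxopentanoic acid]
Product: 10 methyl (3R)-5-hydroxy-3-methylpentanoate
Conditions: BH3·SMe2 (1.1 equiv), THF, −10 → 23 °C; then H2O
Reagents that add atoms: none
Why: Borane reduces a free carboxylic acid much faster than an ester, which differentiates the two arms of the desymmetrised glutarate so that its bought stereocentre becomes C13 (R in the target); the product is used at once to avoid lactonisation.

Step 5
Reactants: 10 methyl (3R)-5-hydroxy-3-methylpentanoate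
Product: 11 methyl (3S)-5-iodo-3-methylpentanoate
Conditions: I2, PPh3, imidazole, CH2Cl2, 0 °C
Reagents that add atoms: iodine, II
Why: Appel-type iodination of a primary alcohol proceeds by SN2 displacement of the alkoxyphosphonium ion, remote from the stereocentre (the descriptor changes only through CIP priorities).

Step 6
Reactants: 11 methyl (3S)-5-iodo-3-methylpentanoate; 8 enol triflate
Product: 13 methyl (3R)-5-[(5R,6R)-6-(dimethoxymethyl)-2,6-dimethyl-5-(prop-1-en-2-yl)cyclohex-1-en-1-yl]-3-methylpentanoate, via alkylzinc iodide 12 (not isolated)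
Conditions: Zn dust (activated with cat. BrCH2CH2Br/TMSCl), LiCl, THF, 40 °C; then 8, PdCl2(dppf)·CH2Cl2 (5 mol %), THF/NMP, 55 °C
Reagents that add atoms: none
Why: Zinc insertion into the primary iodide tolerates the ester, and Negishi sp2–sp3 coupling with a wide-bite-angle palladium catalyst replaces the triflate without moving the double bond, creating the tetrasubstituted C8=C9 alkene and the C9–C11 bond while leaving C5, C10 and C13 untouched.

Step 7
Reactants: 13 acetal ester
Product: 14 methyl (3R)-5-[(5R,6R)-6-formyl-2,6-dimethyl-5-(prop-1-en-2-yl)cyclohex-1-en-1-yl]-3-methylpentanoate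
Conditions: PPTS (0.2 equiv), acetone/H2O 9:1, 45 °C
Reagents that add atoms: water, O
Why: This is a mild acid-catalysed acetal hydrolysis in which the liberated aldehyde sits on a quaternary carbon and can neither epimerise nor move into conjugation, and the weak acid should leave the isopropenyl group unprotonated.

Step 8
Reactants: 14 aldehyde ester; 15 vinyltriphenylphosphonium bromide
Product: 17 methyl (3R)-3-methyl-5-[(4aR,8aR)-2,5,5,8a-tetramethyl-3,4,4a,5,6,8a-hexahydronaphthalen-1-yl]pentanoate (methyl ent-labda-1,8-dien-15-oate), via phosphonium ylide 16 (not isolated)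
Conditions: 15 (1.5 equiv), Fe(acac)3 (30 mol %), Ph(i-PrO)SiH2 (2 equiv), K2CO3 (3 equiv, dry powder), 1,2-dichloroethane (0.05 M, alcohol-free), Ar, 23 → 45 °C
Reagents that add atoms: none
Why: Proposed new method: Fe(acac)3 and the silane give an iron hydride that transfers H• to the CH2 terminus of the isopropenyl group, the tertiary C4 radical adds to the unsubstituted carbon of 15 (C4–C3 bond), and Fe(II) returns an electron to the strongly electrophilic α-phosphonio radical, so that ylide 16 forms with its carbanionic C2 five bonds away from the formyl carbon C1. C2 then attacks C1 in a 6-exo-trig closure (C2–C1 bond) and the oxaphosphetane collapses to the cis C1=C2 alkene of ring A and Ph3P=O, so the activating group leaves in the same event and the vinylphosphonium salt acts as a traceless ethylene equivalent. The closest known reaction types are the iron-hydride-initiated Giese/aldol radical–polar crossover annulation of γ,δ-unsaturated aldehydes with enals, the photoredox three-component olefination in which an alkyl radical adds to a vinylphosphonium salt and the reduced adduct undergoes a Wittig reaction, and the anionic cycloalkene synthesis with Schweizer's reagent; only their combination is new. No stereocentre is created: C4 becomes a non-stereogenic quaternary carbon, and the trans ring fusion is inherited from C5 and C10, whose tert-alkyl and formyl substituents are trans-diequatorial on the ring-B half-chair and therefore within bonding distance. The step needs hydrogen-atom transfer to the isopropenyl group only, which is secured because the C8=C9 alkene is tetrasubstituted and shielded and the cationic vinyl group of 15 is electron-poor, and it needs ring closure to outrun protonation, which is secured by the alcohol-free medium, the non-enolisable neopentyl aldehyde and dilution. K2CO3 takes up bromide and supplies the oxygen ligand through which the silane regenerates Fe–H, and on warming it should return any adduct parked as phosphonium salt to 16 (solid–liquid Wittig conditions).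

Step 9
Reactants: 17 diene ester
Product: 18 methyl (3R)-3-methyl-5-[(4aR,8aR)-2,5,5,8a-tetramethyl-3,4,4a,5,6,7,8,8a-octahydronaphthalen-1-yl]pentanoate (methyl ent-labd-8-en-15-oate)
Conditions: H2 (1 atm), 10% Pd/C, EtOAc, 23 °C
Reagents that add atoms: none
Why: Heterogeneous catalytic hydrogenation discriminates by substitution, so the cis-disubstituted C1=C2 alkene should be saturated while the tetrasubstituted, doubly flanked C8=C9 alkene stays off the catalyst surface; no stereocentre is formed.

Step 10
Reactants: 18 methyl ent-labd-8-en-15-oate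
Product: 19 (3R)-3-methyl-5-[(4aR,8aR)-2,5,5,8a-tetramethyl-3,4,4a,5,6,7,8,8a-octahydronaphthalen-1-yl]pentanoic acid [(13R)-ent-labd-8-en-15-oic acid]
Conditions: LiOH·H2O, THF/MeOH/H2O, 40 °C; then 1 M HCl
Reagents that add atoms: lithium hydroxide, [Li+].[OH-]
Why: This is the saponification of an unhindered methyl ester, and C13 is β to the carbonyl group and cannot epimerise.

Step 11
Reactants: 20 (R)-(+)-glycidol
Product: 21 (S)-glycidyl acetate {[(2S)-oxiran-2-yl]methyl acetate}
Conditions: Ac2O, Et3N, DMAP (cat.), CH2Cl2, 0 °C
Reagents that add atoms: acetic anhydride, CC(=O)OC(C)=O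
Why: DMAP-catalysed O-acetylation of the primary alcohol leaves the epoxide and its stereocentre untouched (R becomes S only because the CIP priorities change).

Step 12
Reactants: 19 (13R)-ent-labd-8-en-15-oic acid; 21 (S)-glycidyl acetate
Product: 22 (2R)-3-acetoxy-2-hydroxypropyl (3R)-3-methyl-5-[(4aR,8aR)-2,5,5,8a-tetramethyl-3,4,4a,5,6,7,8,8a-octahydronaphthalen-1-yl]pentanoate (target)
Conditions: 21 (1.5 equiv), (salen)Co(III) catalyst (3 mol %, the enantiomer matched to 21), i-Pr2NEt (1 equiv), MTBE, 23 °C
Reagents that add atoms: none
Why: In this cobalt(III)–salen-catalysed addition of a carboxylic acid to a terminal epoxide the carboxylate attacks the unsubstituted epoxide carbon by SN2, the C–O bond at the stereocentre is not broken so the glycerol C2 configuration is carried over (R in 22), and room temperature with only a hindered amine present should limit 1,2-acyl migration.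

## Compound list

1 | (S)-(+)-carvone | O=C1C(C)=CC[C@H](C(C)=C)C1 | starting material
2 | lithium cross-conjugated dienolate of 1 | [Li]OC1=C[C@@H](C(C)=C)CC=C1C | intermediate
3 | (5S,6RS)-2,6-dimethyl-5-(prop-1-en-2-yl)cyclohex-2-en-1-one (C6 epimer mixture) | O=C1C(C)=CC[C@H](C(C)=C)C1C | intermediate
4 | lithium cross-conjugated dienolate of 3 | [Li]OC1=C(C)[C@@H](C(C)=C)CC=C1C | intermediate
5 | {[(3R)-2,6-dimethyl-3-(prop-1-en-2-yl)cyclohexa-1,5-dien-1-yl]oxy}trimethylsilane | C[Si](C)(C)OC1=C(C)[C@@H](C(C)=C)CC=C1C | intermediate
6 | (5R,6S)-6-(dimethoxymethyl)-2,6-dimethyl-5-(prop-1-en-2-yl)cyclohex-2-en-1-one | O=C1C(C)=CC[C@H](C(C)=C)[C@@]1(C)C(OC)OC | intermediate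
7 | lithium C8=C9 enolate from conjugate reduction of 6 | [Li]OC1=C(C)CC[C@H](C(C)=C)[C@@]1(C)C(OC)OC | intermediate
8 | (5R,6R)-6-(dimethoxymethyl)-2,6-dimethyl-5-(prop-1-en-2-yl)cyclohex-1-en-1-yl trifluoromethanesulfonate | O=S(=O)(OC1=C(C)CC[C@H](C(C)=C)[C@@]1(C)C(OC)OC)C(F)(F)F | intermediate
9 | methyl (R)-3-methylglutarate (monomethyl ester) | COC(=O)C[C@H](C)CC(=O)O | starting material
10 | methyl (3R)-5-hydroxy-3-methylpentanoate | COC(=O)C[C@H](C)CCO | intermediate
11 | methyl (3S)-5-iodo-3-methylpentanoate | COC(=O)C[C@H](C)CCI | intermediate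
12 | [(3S)-5-methoxy-3-methyl-5-oxopentyl]zinc iodide | COC(=O)C[C@H](C)CC[Zn]I | intermediate
13 | methyl (3R)-5-[(5R,6R)-6-(dimethoxymethyl)-2,6-dimethyl-5-(prop-1-en-2-yl)cyclohex-1-en-1-yl]-3-methylpentanoate | COC(=O)C[C@H](C)CCC1=C(C)CC[C@H](C(C)=C)[C@@]1(C)C(OC)OC | intermediate
14 | methyl (3R)-5-[(5R,6R)-6-formyl-2,6-dimethyl-5-(prop-1-en-2-yl)cyclohex-1-en-1-yl]-3-methylpentanoate | COC(=O)C[C@H](C)CCC1=C(C)CC[C@H](C(C)=C)[C@@]1(C)C=O | intermediate
15 | vinyltriphenylphosphonium bromide | C=C[P+](c1ccccc1)(c1ccccc1)c1ccccc1.[Br-] | starting material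
16 | ylide of 14 elongated at C4 by CH2–CH=PPh3 (formyl group still present) | COC(=O)C[C@H](C)CCC1=C(C)CC[C@H](C(C)(C)CC=P(c2ccccc2)(c2ccccc2)c2ccccc2)[C@@]1(C)C=O | intermediate
17 | methyl ent-labda-1,8-dien-15-oate (13R) | COC(=O)C[C@H](C)CCC1=C(C)CC[C@@H]2C(C)(C)CC=C[C@@]12C | intermediate
18 | methyl ent-labd-8-en-15-oate (13R) | COC(=O)C[C@H](C)CCC1=C(C)CC[C@@H]2C(C)(C)CCC[C@@]12C | intermediate
19 | (13R)-ent-labd-8-en-15-oic acid | OC(=O)C[C@H](C)CCC1=C(C)CC[C@@H]2C(C)(C)CCC[C@@]12C | intermediate
20 | (R)-(+)-glycidol | OC[C@@H]1CO1 | starting material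
21 | (S)-glycidyl acetate | CC(=O)OC[C@@H]1CO1 | intermediate
22 | CNP0137802.3 | CC(=O)OC[C@@H](O)COC(=O)C[C@H](C)CCC1=C(C)CC[C@@H]2C(C)(C)CCC[C@@]12C | target

## Step count and risks

Total step count: 12.
Longest linear sequence: 9 steps (1, 2, 3, 6, 7, 8, 9, 10, 12).

**Step 8 (labelled step).**
- What may go wrong: the α-phosphonio radical or the ylide may be quenched by hydrogen-atom or proton transfer before ring closure. Iron turnover may stall once bromide displaces the oxygen ligands. Hydride transfer to the vinylphosphonium salt itself may compete.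
- Fallback with known chemistry, setting out from 14 and returning at 17. The established iron-hydride Giese/aldol annulation of the γ,δ-unsaturated aldehyde 14 with acrolein (Fe(acac)3 cat., Ph(i-PrO)SiH2, DCE/ethylene glycol, 0 °C) forms the same two ring bonds. It should give methyl ent-2-formyl-1-hydroxylabd-8-en-15-oate F1 as a diastereomer mixture. Mesylation and elimination (MsCl, Et3N; then DBU) should give methyl ent-2-formyllabda-1,8-dien-15-oate F2. Tsuji–Wilkinson decarbonylation (RhCl(PPh3)3, PhCN, 130 °C) removes the extra carbon and leads to 17.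

**Step 6.**
- What may go wrong: transmetalation and reductive elimination may be slow at a palladium centre flanked by the quaternary C10 and the methyl-bearing C8. β-Hydride elimination of the alkyl ligand and reduction of the triflate would then take over.
- Fallback setting out from 8 and returning at 13, with steps 4 and 5 no longer needed. A Heck reaction of 8 with methyl vinyl ketone (Pd(OAc)2, PPh3, Et3N, DMF, 70 °C), in which only a small alkene has to reach palladium, should give the β-ionone-type dienone (E)-4-[(5R,6R)-6-(dimethoxymethyl)-2,6-dimethyl-5-(prop-1-en-2-yl)cyclohex-1-en-1-yl]but-3-en-2-one F3. 1,4-Reduction with Stryker's reagent should give the saturated methyl ketone 4-[(5R,6R)-6-(dimethoxymethyl)-2,6-dimethyl-5-(prop-1-en-2-yl)cyclohex-1-en-1-yl]butan-2-one F4. Horner–Wadsworth–Emmons olefination (trimethyl phosphonoacetate, NaH, THF), with removal of the Z isomer, should give methyl (E)-5-[(5R,6R)-6-(dimethoxymethyl)-2,6-dimethyl-5-(prop-1-en-2-yl)cyclohex-1-en-1-yl]-3-methylpent-2-enoate F5. Copper-hydride asymmetric conjugate reduction (Cu(OAc)2, chiral bisphosphine of the sense that gives 13R, PMHS, t-BuOH, toluene) then sets C13 under catalyst control and gives 13.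

**Step 12.**
- What may go wrong: regiocontrol of the epoxide opening may be incomplete. 1,2-Acyl migration or acetyl exchange may occur in the product, which has a free secondary hydroxyl group between two esters.
- Fallback setting out from 19 and returning at 22. Steglich esterification with commercial (S)-solketal (EDC, DMAP, CH2Cl2) should give [(4R)-2,2-dimethyl-1,3-dioxolan-4-yl]methyl (13R)-ent-labd-8-en-15-oate F6. Acetonide cleavage (80% aq. AcOH, 40 °C) should give (2R)-2,3-dihydroxypropyl (13R)-ent-labd-8-en-15-oate F7. Selective acetylation of the primary hydroxyl group (AcCl, 2,4,6-collidine, CH2Cl2, −78 °C) should give 22.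

## Further compounds

F1 | step 8 | methyl ent-2-formyl-1-hydroxylabd-8-en-15-oate (C1/C2 diastereomer mixture) | COC(=O)C[C@H](C)CCC1=C(C)CC[C@@H]2C(C)(C)CC(C=O)C(O)[C@@]12C
F2 | step 8 | methyl ent-2-formyllabda-1,8-dien-15-oate | COC(=O)C[C@H](C)CCC1=C(C)CC[C@@H]2C(C)(C)CC(C=O)=C[C@@]12C
F3 | step 6 | (E)-4-[(5R,6R)-6-(dimethoxymethyl)-2,6-dimethyl-5-(prop-1-en-2-yl)cyclohex-1-en-1-yl]but-3-en-2-one | CC(=O)/C=C/C1=C(C)CC[C@H](C(C)=C)[C@@]1(C)C(OC)OC
F4 | step 6 | 4-[(5R,6R)-6-(dimethoxymethyl)-2,6-dimethyl-5-(prop-1-en-2-yl)cyclohex-1-en-1-yl]butan-2-one | CC(=O)CCC1=C(C)CC[C@H](C(C)=C)[C@@]1(C)C(OC)OC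
F5 | step 6 | methyl (E)-5-[(5R,6R)-6-(dimethoxymethyl)-2,6-dimethyl-5-(prop-1-en-2-yl)cyclohex-1-en-1-yl]-3-methylpent-2-enoate | COC(=O)/C=C(\C)CCC1=C(C)CC[C@H](C(C)=C)[C@@]1(C)C(OC)OC
F6 | step 12 | [(4R)-2,2-dimethyl-1,3-dioxolan-4-yl]methyl (13R)-ent-labd-8-en-15-oate | CC1(C)OC[C@H](COC(=O)C[C@H](C)CCC2=C(C)CC[C@@H]3C(C)(C)CCC[C@@]23C)O1
F7 | step 12 | (2R)-2,3-dihydroxypropyl (13R)-ent-labd-8-en-15-oate | OC[C@@H](O)COC(=O)C[C@H](C)CCC1=C(C)CC[C@@H]2C(C)(C)CCC[C@@]12C
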